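Retrosynthetic overview
- The C7=C8 enoate of ring B is carried one oxidation level higher, as a C7 ketone/enol. This extra oxygen is removed after the key step by enol triflation and formate reduction. Both acids travel as tert-butyl esters.
- Key disconnection: C9-C10 (closes ring B) together with C8=C9. A monocyclic ring A beta-keto ester, 5-methyl-4-oxohexanal and one hydrogen atom from a silane are joined in one flask by Knoevenagel condensation, iron-hydride hydrogen-atom transfer and 6-endo radical conjugate addition.
- Enabling feature: in ring B, C9 is bonded to C8, the carbon that bears the C14 carboxyl group. With C7 as a ketone, C8 is an active methylene and C9 becomes the beta carbon of a doubly activated alkylidene. C9 then lies in a 1,6-relation to C10, which the C1=C10 alkene of ring A turns into a nucleophilic tertiary radical.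
- Ring A is formed first (step 3) and ring B second (step 9). Ring A comes from an asymmetric Michael addition (sets C4), aldol condensation, CBS reduction and a Johnson-Claisen rearrangement. The rearrangement passes the C1-O chirality to C5, moves the alkene to C1=C10 and removes the ring oxygen.

Key step: step 9

Remark: positions follow abietane numbering (C18 = carboxyl carbon on C4, C14 = carboxyl carbon on C8). The target is read as (4R,5R,9R,10S), that is 4-beta-methyl, 5-alpha-H, 9-alpha-H and 10-beta-methyl, the same configuration as abietic acid.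

Step 1
Reactants: 1 tert-butyl propanoate; 2 ethyl formate
Product: 3 tert-butyl 2-methyl-3-oxopropanoate
Conditions: LiN(iPr)2, THF, -78 °C; then 2, -78 → 0 °C; aq. NH4Cl
Reagents that add atoms: none
Why: Crossed Claisen condensation (formylation) of the ester enolate with a non-enolisable formate gives the alpha-formyl ester, whose alpha carbon is configurationally labile and is therefore carried on as the racemate.

Step 2
Reactants: 3 tert-butyl 2-methyl-3-oxopropanoate; 4 pent-1-en-3-one
Product: 5 tert-butyl (2R)-2-formyl-2-methyl-5-oxoheptanoate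
Conditions: 6'-hydroxy-9-O-(9-phenanthryl)quinidine (10 mol %), CH2Cl2, -25 °C
Reagents that add atoms: none
Why: Organocatalytic asymmetric Michael addition of an alpha-substituted 1,3-dicarbonyl donor to a vinyl ketone, in which the bifunctional catalyst binds the enolate at its quinuclidinium and the enone at its phenol, tells the small formyl group from the bulky tert-butyl ester and so sets the quaternary C4 as R.

Step 3
Reactants: 5 tert-butyl (2R)-2-formyl-2-methyl-5-oxoheptanoate
Product: 6 tert-butyl (1R)-1,3-dimethyl-4-oxocyclohex-2-ene-1-carboxylate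
Conditions: pyrrolidine, AcOH (20 mol % each), 4 Å MS, toluene, 60 °C
Reagents that add atoms: none
Why: Intramolecular aldol condensation (second half of a Robinson annulation), in which only the ethyl-side methylene (C10) can reach the non-enolisable aldehyde (C5) through a six-membered ring, closing ring A and leaving C4 untouched.

Step 4
Reactants: 6 tert-butyl (1R)-1,3-dimethyl-4-oxocyclohex-2-ene-1-carboxylate
Product: 7 tert-butyl (1R,4R)-4-hydroxy-1,3-dimethylcyclohex-2-ene-1-carboxylate
Conditions: (S)-Me-CBS oxazaborolidine (10 mol %), BH3·SMe2, THF, -30 °C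
Reagents that add atoms: none
Why: The CBS reduction is reagent-controlled: the alkenyl side of the ketone acts as the large group, so the (S)-oxazaborolidine should give the (4R)-carbinol (abietane C1) with OH cis to the C4 methyl group.

Step 5
Reactants: 7 tert-butyl (1R,4R)-4-hydroxy-1,3-dimethylcyclohex-2-ene-1-carboxylate; 8 triethyl orthoacetate
Product: 10 tert-butyl (1R,2R)-2-(2-ethoxy-2-oxoethyl)-1,3-dimethylcyclohex-3-ene-1-carboxylate, via mixed ketene acetal 9 (not isolated)
Conditions: 8 (excess), EtCO2H (5 mol %), 140 °C, EtOH distilled off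
Reagents that add atoms: none
Why: In the Johnson-Claisen rearrangement the suprafacial [3,3] shift hands the C1-O configuration on to C5, placing the acetate arm cis to the C4 methyl group and trans to the ester, moving the alkene to C1=C10 and removing the oxygen from ring A.

Step 6
Reactants: 10 tert-butyl (1R,2R)-2-(2-ethoxy-2-oxoethyl)-1,3-dimethylcyclohex-3-ene-1-carboxylate; 11 tert-butyl acetate
Product: 12 tert-butyl (1R,2R)-2-(4-tert-butoxy-2,4-dioxobutyl)-1,3-dimethylcyclohex-3-ene-1-carboxylate
Conditions: 11, LiN(iPr)2 (3.5 equiv each), THF, -78 °C; then 10, -78 → 0 °C; aq. NH4Cl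
Reagents that add atoms: none
Why: Crossed Claisen condensation of the unhindered ethyl ester with excess lithium enolate of tert-butyl acetate gives the beta-keto ester, while the neopentyl tert-butyl ester on C4 is too hindered to react and no stereocentre is touched.

Step 7
Reactants: 13 pent-4-enoyl chloride; 14 isopropylmagnesium chloride
Product: 15 2-methylhept-6-en-3-one
Conditions: Fe(acac)3 (3 mol %), THF, -78 °C
Reagents that add atoms: none
Why: Iron-catalysed acylation of a Grignard reagent by an acid chloride stops at the ketone because the cross-coupling is much faster than carbonyl addition at low temperature.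

Step 8
Reactants: 15 2-methylhept-6-en-3-one
Product: 16 5-methyl-4-oxohexanal
Conditions: O3, CH2Cl2, -78 °C; then Me2S
Reagents that add atoms: ozone [O-][O+]=O
Why: Ozonolysis with reductive work-up cleaves the terminal alkene to the aldehyde and leaves the ketone untouched.

Step 9
Reactants: 12 tert-butyl (1R,2R)-2-(4-tert-butoxy-2,4-dioxobutyl)-1,3-dimethylcyclohex-3-ene-1-carboxylate; 16 5-methyl-4-oxohexanal
Product: 18 di-tert-butyl (4R,5R,9R,10S)-7-hydroxy-13-oxo-13,14-secoabiet-7-ene-14,18-dioate (enol form), via Z-alkylidene beta-keto ester 17 (not isolated)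
Conditions: piperidine, AcOH (10 mol % each), 4 Å MS, EtOH, 0 → 23 °C; then Fe(acac)3 (20 mol %), PhSiH3, 60 °C, same flask
Reagents that add atoms: none
Why: Proposed new method: piperidinium acetate condenses the C8 active methylene of 12 with the aldehyde of 16 (Knoevenagel) to alkylidene 17, then the iron hydride formed from Fe(acac)3 and PhSiH3 transfers a hydrogen atom to C1 of the ring A alkene, the tertiary C10 radical adds to C9, and the resulting 1,3-dicarbonyl radical is reduced by divalent iron and protonated by ethanol to enol 18. The closest known reaction types are the domino Knoevenagel/cyclisation of alkylidene 1,3-dicarbonyl compounds made in situ and the iron-hydride reductive olefin coupling (hydrogen-atom-transfer Giese reaction), which builds quaternary carbons intramolecularly on enones and enoates; new are their union in one flask and the alkylidene beta-keto ester as acceptor. Ring B closes in the 6-endo-trig mode, because the nucleophilic tertiary radical is polarity-matched with the beta carbon C9 and 5-exo attack at C8 would give an unstabilised radical. C10 is set by ring A: with the C5 arm and the C4 ester equatorial, the axial C4 methyl group blocks the beta face, so C9 bonds from the alpha face, the C10 methyl group ends up axial and the ring fusion trans. C9 is set by the alkene geometry in a chair-like transition state: only the Z isomer of 17 (side chain trans to C7, the favoured and equilibrating isomer) can turn C9 toward C10 without allylic 1,3-strain between C11 and C6, and it places the side chain equatorial (9-alpha-H). The step needs hydrogen-atom transfer to C1=C10 rather than to C8=C9, which the substrate secures by offering the hydride an electron-rich, open ring CH next to a beta-substituted electron-poor acceptor, the same donor/acceptor discrimination on which reductive olefin coupling rests.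

Step 10
Reactants: 18 di-tert-butyl (4R,5R,9R,10S)-7-hydroxy-13-oxo-13,14-secoabiet-7-ene-14,18-dioate (enol form)
Product: 19 di-tert-butyl (4R,5R,9R,10S)-13-oxo-7-(trifluoromethylsulfonyloxy)-13,14-secoabiet-7-ene-14,18-dioate
Conditions: NaH (1 equiv), Et2O, 0 °C; then Tf2O, -78 → 0 °C
Reagents that add atoms: trifluoromethanesulfonic anhydride O=S(=O)(OS(=O)(=O)C(F)(F)F)C(F)(F)F
Why: O-sulfonylation of the sodium enolate is chemoselective because one equivalent of base deprotonates only the far more acidic beta-keto ester and not the C13 ketone, and it fixes the double bond at C7=C8.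

Step 11
Reactants: 19 di-tert-butyl (4R,5R,9R,10S)-13-oxo-7-(trifluoromethylsulfonyloxy)-13,14-secoabiet-7-ene-14,18-dioate
Product: 20 di-tert-butyl (4R,5R,9R,10S)-13-oxo-13,14-secoabiet-7-ene-14,18-dioate
Conditions: Pd(OAc)2 (5 mol %), PPh3 (10 mol %), HCO2H, Et3N, DMF, 60 °C
Reagents that add atoms: none
Why: In the palladium-catalysed formate reduction of the enol triflate, oxidative addition to zerovalent palladium, formate decarboxylation and reductive elimination replace OTf by H without moving the C7=C8 double bond or touching C9.

Step 12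
Reactants: 20 di-tert-butyl (4R,5R,9R,10S)-13-oxo-13,14-secoabiet-7-ene-14,18-dioate
Product: 21 (4R,5R,9R,10S)-13-oxo-13,14-secoabiet-7-ene-14,18-dioic acid (CNP0333046.1)
Conditions: CF3CO2H, CH2Cl2, 0 → 23 °C
Reagents that add atoms: none
Why: Acidolysis with E1 loss of isobutene frees both carboxylic acids, avoids the forcing saponification that a neopentyl C4 ester would need and cannot epimerise C9.

Compound list
1 | tert-butyl propanoate | CCC(=O)OC(C)(C)C | starting material
2 | ethyl formate | CCOC=O | starting material
3 | tert-butyl 2-methyl-3-oxopropanoate (racemic, enolisable) | CC(C=O)C(=O)OC(C)(C)C | intermediate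
4 | pent-1-en-3-one (ethyl vinyl ketone) | CCC(=O)C=C | starting material
5 | tert-butyl (2R)-2-formyl-2-methyl-5-oxoheptanoate | CCC(=O)CC[C@](C)(C=O)C(=O)OC(C)(C)C | intermediate
6 | tert-butyl (1R)-1,3-dimethyl-4-oxocyclohex-2-ene-1-carboxylate | CC1=C[C@@](C)(CCC1=O)C(=O)OC(C)(C)C | intermediate
7 | tert-butyl (1R,4R)-4-hydroxy-1,3-dimethylcyclohex-2-ene-1-carboxylate (OH cis to the 1-methyl group) | CC1=C[C@@](C)(CC[C@H]1O)C(=O)OC(C)(C)C | intermediate
8 | triethyl orthoacetate | CC(OCC)(OCC)OCC | starting material
9 | tert-butyl (1R,4R)-4-[(1-ethoxyethenyl)oxy]-1,3-dimethylcyclohex-2-ene-1-carboxylate (mixed ketene acetal, not isolated) | CC1=C[C@@](C)(CC[C@H]1OC(=C)OCC)C(=O)OC(C)(C)C | intermediate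
10 | tert-butyl (1R,2R)-2-(2-ethoxy-2-oxoethyl)-1,3-dimethylcyclohex-3-ene-1-carboxylate | CCOC(=O)C[C@@H]1C(C)=CCC[C@@]1(C)C(=O)OC(C)(C)C | intermediate
11 | tert-butyl acetate | CC(=O)OC(C)(C)C | starting material
12 | tert-butyl (1R,2R)-2-(4-tert-butoxy-2,4-dioxobutyl)-1,3-dimethylcyclohex-3-ene-1-carboxylate | CC(C)(C)OC(=O)CC(=O)C[C@@H]1C(C)=CCC[C@@]1(C)C(=O)OC(C)(C)C | intermediate
13 | pent-4-enoyl chloride | C=CCCC(=O)Cl | starting material
14 | isopropylmagnesium chloride | CC(C)[Mg]Cl | starting material
15 | 2-methylhept-6-en-3-one | CC(C)C(=O)CCC=C | intermediate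
16 | 5-methyl-4-oxohexanal | CC(C)C(=O)CCC=O | intermediate
17 | tert-butyl (1R,2R)-2-[(3Z)-3-(tert-butoxycarbonyl)-8-methyl-2,7-dioxonon-3-en-1-yl]-1,3-dimethylcyclohex-3-ene-1-carboxylate (not isolated) | CC(C)C(=O)CC/C=C(\C(=O)OC(C)(C)C)C(=O)C[C@@H]1C(C)=CCC[C@@]1(C)C(=O)OC(C)(C)C | intermediate
18 | di-tert-butyl (4R,5R,9R,10S)-7-hydroxy-13-oxo-13,14-secoabiet-7-ene-14,18-dioate (enol form of the 7-oxo beta-keto ester) | CC(C)C(=O)CC[C@H]1C(C(=O)OC(C)(C)C)=C(O)C[C@@H]2[C@]1(C)CCC[C@@]2(C)C(=O)OC(C)(C)C | intermediate
19 | di-tert-butyl (4R,5R,9R,10S)-13-oxo-7-(trifluoromethylsulfonyloxy)-13,14-secoabiet-7-ene-14,18-dioate | CC(C)C(=O)CC[C@H]1C(C(=O)OC(C)(C)C)=C(OS(=O)(=O)C(F)(F)F)C[C@@H]2[C@]1(C)CCC[C@@]2(C)C(=O)OC(C)(C)C | intermediate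
20 | di-tert-butyl (4R,5R,9R,10S)-13-oxo-13,14-secoabiet-7-ene-14,18-dioate | CC(C)C(=O)CC[C@H]1C(C(=O)OC(C)(C)C)=CC[C@@H]2[C@]1(C)CCC[C@@]2(C)C(=O)OC(C)(C)C | intermediate
21 | (4R,5R,9R,10S)-13-oxo-13,14-secoabiet-7-ene-14,18-dioic acid (CNP0333046.1) | CC(C)C(=O)CC[C@H]1C(C(=O)O)=CC[C@@H]2[C@]1(C)CCC[C@@]2(C)C(=O)O | target

Total step count: 12. Longest linear sequence: 10 (steps 1 to 6 and 9 to 12). Steps 7 and 8 are the side branch.

Steps most likely to fail

Step 9 (proposed new method).
- Possible failure: hydrogen-atom or hydride transfer to the electron-poor C8=C9 bond, giving plain reduction of the alkylidene.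
- Possible failure: Michael addition of a second molecule of the beta-keto ester to the alkylidene, or deconjugation of the alkylidene toward C11.
- Possible failure: erosion of the C9 configuration if the E isomer cyclises competitively.
- Fallback by known chemistry: iron-hydride radical conjugate addition followed by aldol ring closure, a radical-polar crossover annulation. It sets out from 10 and comes back at 20. Reduction of the ethyl ester of 10 by iBu2AlH at -78 °C gives tert-butyl (1R,2R)-1,3-dimethyl-2-(2-oxoethyl)cyclohex-3-ene-1-carboxylate F1. Wittig olefination of 16 by Ph3P=CHCO2tBu gives tert-butyl (E)-7-methyl-6-oxooct-2-enoate F2. Fe(acac)3 and PhSiH3 in ethanol join the two. The C10 radical of F1 adds to C9 of F2, and the iron enolate closes on the C7 aldehyde to give di-tert-butyl 7-hydroxy-13-oxo-13,14-secoabietane-14,18-dioate (5-alpha-H, 9-alpha-H, 10-beta-methyl, mixture at C7 and C8) F3. Mesylation and elimination by DBU return to the route at 20, so steps 6, 10 and 11 are bypassed.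

Step 2.
- Possible failure: insufficient facial discrimination of the formyl ester enolate, or loss of enantiopurity by retro-Michael addition.
- Fallback: replace the catalytic asymmetric bond formation by a reagent-controlled reduction of the racemate. It sets out from 3 and 4 and comes back at 7. Et3N-catalysed Michael addition gives racemic tert-butyl 2-formyl-2-methyl-5-oxoheptanoate F4. This is cyclised as in step 3 to racemic tert-butyl 1,3-dimethyl-4-oxocyclohex-2-ene-1-carboxylate F5. The (S)-Me-CBS/BH3 reduction sets the carbinol carbon with the same sense in both enantiomers. The racemate is thus turned into two diastereomers, 7 and tert-butyl (1S,4R)-4-hydroxy-1,3-dimethylcyclohex-2-ene-1-carboxylate F6. These are separated by chromatography, and the route continues from 7.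

Step 5.
- Possible failure: slow rearrangement, because the new bond is made next to the quaternary C4.
- Possible failure: acid-promoted dehydration of the allylic alcohol to a diene, or loss of the tert-butyl ester on long heating.
- Fallback: replace the thermal, acid-catalysed orthoester exchange by an anionic ester-enolate rearrangement and rebuild the beta-keto ester from the acid. It sets out from 7 and comes back at 12. Acetylation (Ac2O, DMAP) gives tert-butyl (1R,4R)-4-acetoxy-1,3-dimethylcyclohex-2-ene-1-carboxylate F7. Ireland-Claisen rearrangement (LiN(iPr)2, Me3SiCl, THF, -78 °C to gentle warming) gives [(1R,6R)-6-(tert-butoxycarbonyl)-2,6-dimethylcyclohex-2-en-1-yl]acetic acid F8. Activation by carbonyldiimidazole and chain extension by Mg(O2CCH2CO2tBu)2 return to the route at 12, bypassing 10.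

Further compounds
F1 | step 9 | tert-butyl (1R,2R)-1,3-dimethyl-2-(2-oxoethyl)cyclohex-3-ene-1-carboxylate | O=CC[C@@H]1C(C)=CCC[C@@]1(C)C(=O)OC(C)(C)C
F2 | step 9 | tert-butyl (E)-7-methyl-6-oxooct-2-enoate | CC(C)C(=O)CC/C=C/C(=O)OC(C)(C)C
F3 | step 9 | di-tert-butyl 7-hydroxy-13-oxo-13,14-secoabietane-14,18-dioate (5-alpha-H, 9-alpha-H, 10-beta-methyl, mixture at C7 and C8) | CC(C)C(=O)CC[C@H]1C(C(=O)OC(C)(C)C)C(O)C[C@@H]2[C@]1(C)CCC[C@@]2(C)C(=O)OC(C)(C)C
F4 | step 2 | racemic tert-butyl 2-formyl-2-methyl-5-oxoheptanoate | CCC(=O)CCC(C)(C=O)C(=O)OC(C)(C)C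
F5 | step 2 | racemic tert-butyl 1,3-dimethyl-4-oxocyclohex-2-ene-1-carboxylate | CC1=CC(C)(CCC1=O)C(=O)OC(C)(C)C
F6 | step 2 | tert-butyl (1S,4R)-4-hydroxy-1,3-dimethylcyclohex-2-ene-1-carboxylate | CC1=C[C@](C)(CC[C@H]1O)C(=O)OC(C)(C)C
F7 | step 5 | tert-butyl (1R,4R)-4-acetoxy-1,3-dimethylcyclohex-2-ene-1-carboxylate | CC1=C[C@@](C)(CC[C@H]1OC(C)=O)C(=O)OC(C)(C)C
F8 | step 5 | [(1R,6R)-6-(tert-butoxycarbonyl)-2,6-dimethylcyclohex-2-en-1-yl]acetic acid | OC(=O)C[C@@H]1C(C)=CCC[C@@]1(C)C(=O)OC(C)(C)C
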